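**Assumptions**
- The SMILES has no stereocentre and no stereogenic double bond. The target is achiral, so "single enantiomer" does not apply and nothing needs to be set or protected from scrambling.
- I read the chain as 19 unbranched carbons on the ring carbon. The target is 2-hydroxy-5-methoxy-3-nonadecyl-1,4-benzoquinone, C26H44O4.

## Retrosynthetic overview
1. O–CH3 disconnection: the target comes from site-selective Fischer-type etherification of 2,5-dihydroxy-3-nonadecyl-1,4-benzoquinone at the unhindered C5–OH.
2. C3–C1′ disconnection (the only skeletal C–C bond): a new redox-neutral hydrogen-borrowing C–H alkylation of 2,5-dihydroxy-1,4-benzoquinone with 1-nonadecanol.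
3. C18 + C1 disconnection: 1-nonadecanol comes from octadecylmagnesium bromide and formaldehyde.
4. Rings: none is built. The single six-membered quinone ring is bought intact at the correct oxidation level, and no protecting groups are used.

## Forward route

**Step 1**
Reactants: 1, 1-bromooctadecane
Product: 2, 1-nonadecanol (unbranched C19 primary alcohol)
Conditions: Mg, cat. I2, THF, reflux; then dry (CH2O)n, 0 °C → reflux; aq. NH4Cl
Reagents that add atoms: formaldehyde (as paraformaldehyde), C=O
Why: Grignard addition to formaldehyde is a standard one-carbon homologation of a primary alkyl halide to the primary alcohol, it turns a bulk C18 feedstock into the odd C19 chain, and no stereocentre is formed.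

**Step 2**
Reactants: 2, 1-nonadecanol; 3, 2,5-dihydroxy-1,4-benzoquinone
Product: 4, 2,5-dihydroxy-3-nonadecyl-1,4-benzoquinone
Conditions: Shvo's catalyst (2.5 mol %), 3 (3 equiv), 2 added over 6 h, 1,4-dioxane, 110 °C, sealed tube, Ar, 24 h; then air, rt
Reagents that add atoms: none (both partners are numbered reactants; H2O is lost)
Why: Proposed new method: a "quinone-relay" borrowing-hydrogen C–H alkylation of a hydroxy-p-benzoquinone with an unactivated primary alcohol, in which the 16-electron half of Shvo's catalyst dehydrogenates 2 to nonadecanal, the resulting Ru–H/O–H half passes its H2 to 3 (storing it as benzene-1,2,4,5-tetrol), the aldehyde condenses at the nucleophilic C3 of the vinylogous acid 3 (self-catalysed, pKa about 3) and loses water to give an electrophilic o-quinone methide, and that intermediate is reduced at its exocyclic carbon by the tetrol or by Ru–H to give 4 and return 3, so the process is redox-neutral with water as the only by-product (condensation of the aldehyde with the tetrol followed by tautomerisation leads to the same product); the closest known reaction types are Ru/Ir hydrogen-autotransfer alkylation of 1,3-dicarbonyls and 4-hydroxycoumarins with alcohols, Shvo/quinone-coupled alcohol dehydrogenation, and aldehyde/Hantzsch-ester reductive alkylation of hydroxyquinones, which to my knowledge have not been merged on a benzoquinone; no stereocentre is created.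

**Step 3**
Reactants: 4, 2,5-dihydroxy-3-nonadecyl-1,4-benzoquinone
Product: 5, Irisoquin-C, 2-hydroxy-5-methoxy-3-nonadecyl-1,4-benzoquinone
Conditions: MeOH–toluene (4:1), cat. conc. H2SO4, 65 °C, about 4 h (stop at mono-ether)
Reagents that add atoms: methanol, CO
Why: Fischer-type etherification of a vinylogous acid (acid-catalysed addition–elimination of MeOH) occurs at C5, which is flanked by C6–H, while the C2–OH next to the C19 chain is sterically shielded, as in 3-alkyl-2-hydroxyquinones that resist this reaction, so the 2-OH/5-OMe isomer forms and no stereocentre is involved.

## Compound list
1 | 1-bromooctadecane | CCCCCCCCCCCCCCCCCCBr | starting material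
2 | 1-nonadecanol | CCCCCCCCCCCCCCCCCCCO | intermediate (also sold in gram quantities)
3 | 2,5-dihydroxy-1,4-benzoquinone | O=C1C=C(O)C(=O)C=C1O | starting material
4 | 2,5-dihydroxy-3-nonadecyl-1,4-benzoquinone | CCCCCCCCCCCCCCCCCCCC1=C(O)C(=O)C=C(O)C1=O | intermediate
5 | Irisoquin-C (2-hydroxy-5-methoxy-3-nonadecyl-1,4-benzoquinone; achiral) | CCCCCCCCCCCCCCCCCCCC1=C(O)C(=O)C=C(OC)C1=O | target

## Summary
Total steps: 3. Longest linear sequence: 3 (1 → 2 → 4 → 5).

**Steps most likely to fail**

1. **Step 2 (proposed new step).**
   - Risks:
     - The chelating hydroxyquinonate may sequester Ru.
     - Dehydrogenative esterification of 2 may give nonadecyl nonadecanoate.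
     - The quinone methide may be diverted to the 2:1 alkylidene-bis-quinone or the 1-alkenylquinone.
     - 3,6-Dialkylation may occur. It is limited by using 3 equiv of 3, and the excess is removed by filtration because it is insoluble in CH2Cl2/hexane.
   - Fallback (known chemistry): drop hydrogen autotransfer. Oxidise 2 to nonadecanal (TEMPO/PhI(OAc)2, CH2Cl2). Then run the metal-free three-component reductive alkylation of 3 with the aldehyde, Hantzsch ester and cat. L-proline (CH2Cl2, rt), the established route to 3-alkyl-2,5-dihydroxybenzoquinones. This adds one step.

2. **Step 3.**
   - Risks: over-methylation to the 2,5-dimethyl ether, or slow reaction because the waxy substrate dissolves poorly. The regiochemistry can be checked by NOE: OMe ↔ H-6 in 5, versus OMe ↔ C1′-H2 in the wrong isomer.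
   - Fallback: reverse the order of events.
     - Convert 3 to 2,5-dimethoxy-1,4-benzoquinone (MeOH/H+).
     - Mono-hydrolyse with one equivalent of aqueous hydroxide to 2-hydroxy-5-methoxy-1,4-benzoquinone.
     - Install the chain at C3, its only enolic carbon, by reductive alkylation with nonadecanal. No late O-differentiation is then needed.

3. **Step 1.**
   - Risks: Wurtz coupling to hexatriacontane, protonation to octadecane, and slow depolymerisation of paraformaldehyde.
   - Fallback: avoid C–C bond formation. Reduce commercial nonadecanoic acid with LiAlH4 (THF), or purchase 2 directly.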